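A percentage point of the E charged is my unit, and 2 percentage points of them is the gain an option has to beat.

| flask | E | J | Z | temperature | remark | time |
|---|---|---|---|---|---|---|
| north | 0.40 M | 0.080 M | 0.40 mM | 40 °C | the very flask that is asked about, followed so far |  |
| south-east | 0.40 M | 0.054 M | 0.40 mM | 40 °C | run made earlier |  |
| flask | 0.40 M | 0.0800 M | 0.40 mM | 40 °C |  | 50 min |

| run | time / min | Q / % | E / % |
|---|---|---|---|
| north | 2.00 | 20 | 72 |
| north | 6.00 | 36 | 50 |
| north | 12.0 | 35 | 46 |
| north | 15.0 | 37 | 45 |
| north | 25.0 | 37 | 47 |
| north | 30.0 | 35 | 45 |
| north | 40.0 | 38 | 45 |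
| south-east | 0.500 | 3 | 92 |
| south-east | 1.50 | 17 | 79 |
| south-east | 3.00 | 24 | 67 |
| south-east | 4.00 | 28 | 61 |
| south-east | 6.00 | 32 | 56 |
| south-east | 8.00 | 34 | 49 |
| south-east | 10.0 | 37 | 49 |

(readings scatter by 1.5 percentage points)

- noon: change nothing and wait 15 min more
- summer: at 50 min raise the temperature by 25 K, then wait 15 min
- dawn: at 50 min add Z, 100 % of the amount charged, then wait 15 min
- winter: at 50 min take out 90 % of the Q then present, then wait 15 min

- removed Q is counted in
- the earlier runs were read with a standard deviation of 1.5 percentage points
- additions bring no volume worth counting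
- the earlier runs do not show what temperature does; that part of a forecast is a guess

- Q, in percent of the E first charged, at 50 min
- the option that brings most further Q ("none" if no option brings more than 2 percentage points) (noon / summer / dawn / winter / none)
- Q present, with what was taken out counted in, in percent of the E first charged, after noon
- Q present, with what was taken out counted in, in percent of the E first charged, after winter

I first ask which input the answer hangs on. Time hardly matters: north Q reads 37 % at 15.0 min and 38 % at 40.0 min, with a scatter of 1.5 points. J barely shows in Q: the last reading is 37 % at 10.0 min in the south-east run with 0.054 M of J and 38 % at 40.0 min in the north flask with 0.080 M. The share missing from Q plus E reads 14.0 % and 17.0 %, near the J charges of 13.5 % and 20.0 % of the E. So J looks like the limiting reagent of a side loss, and it leaves the north flask a pool p of 80.0 % for Q and E. Z I cannot judge from the readings, for both runs carry 0.40 mM.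

North Q stops near 36.8 % with E at 45 %. Either E and Q have balanced or Z has stopped working, and one Z charge cannot part the two. I wager on the second, supposing that Q takes Z out of its round. Q then forms at a rate going with Z times E, and Z is lost at a rate going with Z times Q, so the Z lost per point of Q goes with Q/E. Summing Q/E over the Q fraction q made, with E as p minus q, gives −q − p·ln(1 − q/p). This is the Z bill, 0.125 for the north flask, and it should scale with the Z charged. So noon and winter stay near 36.8 %. Dawn doubles the bill, and the plateau slope prices that at 15 points, an upper figure since each further point costs more. I pick dawn and leave summer as a guess.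

The forecast gives 37 %, 37 % after noon and 55 % after winter, and picks winter: “This points to a reversible E ⇌ Q equilibrium”. We part on the option and on the figure after winter.

The flask gives 36.0 % at 50 min, 35.9 % after noon and 36.0 % after winter. The best option is dawn, with 10 points where the price said 15 points.

    E + Z → Z + Q (k = 309 M⁻¹ min⁻¹, Ea = 61.0 kJ mol⁻¹)
    E + J → L (k = 1.27 M⁻¹ min⁻¹, Ea = 47.0 kJ mol⁻¹)
    Z + Q → G (k = 2.78 M⁻¹ min⁻¹, Ea = 54.0 kJ mol⁻¹)
    Q → X (k = 2.06 × 10⁻⁴ min⁻¹, Ea = 103 kJ mol⁻¹)
    (constants at 40 °C)

The neighbouring flask differs from this one by its Z, 1.6 × 10⁻⁴ M, which is 40.0 % of this flask's charge, so its bill should be that share of 0.125, or 0.0498. Its Q at 50 min stands at 24.0 %, and that Q on the same pool makes a bill of 0.0453.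

Readings and results come from a simulation with constants of no real substance.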